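The route rests on cutting the O1–C8a bond of the pyranone fused to the saturated ring. That six-membered carbocycle, with C4a, C8a and the C4 carbonyl carbon, is the ring, C1, C2 and carboxyl carbon of (−)-shikimic acid. C8 and C7 keep its C3 and C4 configuration, and C8a lacks only oxygen in place of its vinylic hydrogen. In one operation the distal enol hydroxyl of a cyclohexenyl 1,3-diketone closes onto C8a (6-endo), and palladium with O2 strips the hydrogens from C4a and C8a, so the pyranone appears directly. The precursor already carries the second chromone as C8 aryl ether, all four stereocentres, and a disiloxane bridge across O5 and O6.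

Key step: step 16

**Conventions**
- Shikimate numbering is used up to the diketone precursor and chromone numbering from the ring closure on. Shikimate C1, C2, C3, C4, C5, C6 correspond to chromone C4a, C8a, C8, C7, C6, C5.
- α is the ring face of O3 and O4 of shikimic acid; β is the face of O5.
- ArO = (7-methoxy-4-oxo-2-(2-phenylethyl)-4H-chromen-6-yl)oxy. TIPDS = 1,1,3,3-tetraisopropyldisiloxane-1,3-diyl. TBS = tert-butyldimethylsilyl.
- The target is (5S,6R,7S,8S), that is O5 α, O6 β, O7 α, O8 α.

**Assumption:** 1,3-diketones are drawn in the diketo form although they react as chelated enols.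

**Design remarks**
- (a) The chromone C5 oxygen (shikimate 6α) comes from anti opening of a 5β,6β-epoxide. An ene-type allylic hydroxylation (SeO2) should remove the pseudoaxial 6β hydrogen and return oxygen on that same face, cis to O5. It would also find the doubly activated C3–H.
- (b) The aromatic chromone is built separately and joined with net retention. This spares the carbocycle any Friedel–Crafts or Fries chemistry.
- (c) Three separate bulky silyl ethers on the trans,trans-triol would favour the ring conformer with a pseudoaxial C5–O bond, which is aligned for β-elimination. The disiloxane bridge excludes that conformer.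

**Carbocycle**

Step 1
Reactants: 1 (−)-shikimic acid
Product: 3 methyl 3,4-O-isopropylideneshikimate, via methyl shikimate 2 (not isolated)
Conditions: MeOH, camphorsulfonic acid (cat.), reflux; evaporate; 2,2-dimethoxypropane, acetone, rt
Reagents that add atoms: methanol CO; 2,2-dimethoxypropane COC(C)(C)OC
Why: Fischer esterification followed by acid-catalysed transketalisation, in which only the cis-3,4-diol can form an unstrained cis-fused dioxolane, so O5 stays free and no stereocentre is touched.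

Step 2
Reactants: 3 methyl 3,4-O-isopropylideneshikimate
Product: 5 methyl 3α,4α-(isopropylidenedioxy)cyclohexa-1,5-diene-1-carboxylate, via 5-O-triflate 4 (not isolated)
Conditions: Tf2O, pyridine, CH2Cl2, −20 °C; then DBU, 0 °C to rt
Reagents that add atoms: trifluoromethanesulfonic anhydride O=S(=O)(OS(=O)(=O)C(F)(F)F)C(F)(F)F (its atoms stay only in 4)
Why: Sulfonylation and E2 elimination: once the 5β-triflate is axial only the 6α hydrogen is antiperiplanar (the C4 hydrogen is syn), so the C5=C6 alkene forms while C3 and C4 are untouched.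

Step 3
Reactants: 5 methyl 3α,4α-(isopropylidenedioxy)cyclohexa-1,5-diene-1-carboxylate
Product: 6 methyl 5β,6β-epoxy-3α,4α-(isopropylidenedioxy)cyclohex-1-ene-1-carboxylate
Conditions: mCPBA, Na2HPO4, CH2Cl2, 0 °C to rt
Reagents that add atoms: mCPBA OOC(=O)c1cccc(Cl)c1
Why: Prilezhaev epoxidation picks the C5=C6 alkene, which bears no acyl group, over the ester-bearing C1=C2 alkene, and the α-face acetonide sends the peracid to the β face, which restores the β oxygen at C5.

Step 4
Reactants: 6 methyl 5β,6β-epoxy-3α,4α-(isopropylidenedioxy)cyclohex-1-ene-1-carboxylate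
Product: 7 methyl 5β,6α-dihydroxy-3α,4α-(isopropylidenedioxy)cyclohex-1-ene-1-carboxylate
Conditions: HClO4 (5 mol %), THF/H2O 4:1, 0 °C
Reagents that add atoms: water O
Why: Acid-catalysed anti (SN2-like) epoxide opening occurs at allylic C6 rather than at C5, which is deactivated by the adjacent C4 oxygen, so water enters from the α face with inversion and sets the 6α-hydroxyl trans to the retained 5β-hydroxyl.

Step 5
Reactants: 7 methyl 5β,6α-dihydroxy-3α,4α-(isopropylidenedioxy)cyclohex-1-ene-1-carboxylate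
Product: 8 methyl 3α,4α-(isopropylidenedioxy)-5β,6α-(TIPDS-dioxy)cyclohex-1-ene-1-carboxylate
Conditions: (iPr2SiCl)2O, imidazole, DMF, 0 °C to rt
Reagents that add atoms: 1,3-dichloro-1,1,3,3-tetraisopropyldisiloxane CC(C)[Si](Cl)(C(C)C)O[Si](Cl)(C(C)C)C(C)C
Why: Cyclic disiloxane formation, familiar from trans-diequatorial vicinal diols of pyranosides, gives a seven-membered ring that can span O5 and O6 only when both are (pseudo)equatorial.

Step 6
Reactants: 8 methyl 3α,4α-(isopropylidenedioxy)-5β,6α-(TIPDS-dioxy)cyclohex-1-ene-1-carboxylate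
Product: 9 methyl 3α,4α-dihydroxy-5β,6α-(TIPDS-dioxy)cyclohex-1-ene-1-carboxylate
Conditions: AcOH/H2O 4:1, 55 °C
Reagents that add atoms: none
Why: Acetal hydrolysis of the cis-dioxolane in dilute carboxylic acid should be faster than cleavage of the hindered secondary disiloxane.

Step 7
Reactants: 9 methyl 3α,4α-dihydroxy-5β,6α-(TIPDS-dioxy)cyclohex-1-ene-1-carboxylate
Product: 10 3α,4α-cyclic carbonate of 9
Conditions: 1,1'-carbonyldiimidazole, CH2Cl2, rt
Reagents that add atoms: 1,1'-carbonyldiimidazole O=C(n1ccnc1)n1ccnc1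
Why: Carbonylation of the cis-1,2-diol closes the five-membered cyclic carbonate, which masks O4 and turns allylic O3 into a leaving group in one move.

**Phenol partner**

Step 8
Reactants: 11 2-methoxyhydroquinone
Product: 12 1-(2,5-dihydroxy-4-methoxyphenyl)ethanone
Conditions: AcOH, BF3·OEt2, 90 °C
Reagents that add atoms: acetic acid CC(=O)O
Why: Friedel–Crafts acylation goes to the position para to methoxy and ortho to a hydroxyl, the most activated and least crowded site, and gives the chelated ortho-hydroxy ketone.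

Step 9
Reactants: 12 1-(2,5-dihydroxy-4-methoxyphenyl)ethanone; 13 3-phenylpropanoyl chloride (2.2 equiv)
Product: 14 2-acetyl-5-methoxybenzene-1,4-diyl bis(3-phenylpropanoate)
Conditions: Et3N, DMAP (cat.), CH2Cl2, 0 °C to rt
Reagents that add atoms: none
Why: DMAP-catalysed O-acylation esterifies both phenols, so no separate protecting group is needed for the second hydroxyl.

Step 10
Reactants: 14 2-acetyl-5-methoxybenzene-1,4-diyl bis(3-phenylpropanoate)
Product: 15 4-hydroxy-2-methoxy-5-(3-oxo-5-phenylpentanoyl)phenyl 3-phenylpropanoate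
Conditions: LiN(SiMe3)2 (2.5 equiv), THF, −78 to 0 °C; 1 M HCl
Reagents that add atoms: none
Why: Baker–Venkataraman rearrangement, in which the kinetically formed methyl ketone enolate attacks the neighbouring ortho ester through a six-membered transition state to give the 1,3-diketone.

Step 11
Reactants: 15 4-hydroxy-2-methoxy-5-(3-oxo-5-phenylpentanoyl)phenyl 3-phenylpropanoate
Product: 16 6-hydroxy-7-methoxy-2-(2-phenylethyl)-4H-chromen-4-one
Conditions: conc. HCl (cat.), MeOH, reflux
Reagents that add atoms: none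
Why: Acid-catalysed cyclodehydration of the ortho-hydroxyaryl 1,3-diketone gives the chromone, while the remaining aryl ester is transesterified by methanol and frees the C6 phenol.

**Union and endgame**

Step 12
Reactants: 10 3α,4α-cyclic carbonate of 9; 16 6-hydroxy-7-methoxy-2-(2-phenylethyl)-4H-chromen-4-one
Product: 17 methyl 3α-ArO-4α-hydroxy-5β,6α-(TIPDS-dioxy)cyclohex-1-ene-1-carboxylate
Conditions: Pd2(dba)3·CHCl3 (2.5 mol %), PPh3 (15 mol %), THF, rt to 40 °C
Reagents that add atoms: none
Why: Tsuji–Trost decarboxylative allylic etherification: zerovalent palladium ionises the pseudoaxial C3–O bond from the β face with loss of CO2, the C4 alkoxide deprotonates the phenol, and the phenoxide attacks from the α face at C3, the allyl terminus remote from the ester and less substituted than C1, so two inversions retain the C3 configuration.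

Step 13
Reactants: 17 methyl 3α-ArO-4α-hydroxy-5β,6α-(TIPDS-dioxy)cyclohex-1-ene-1-carboxylate
Product: 18 methyl 3α-ArO-4α-(TBSO)-5β,6α-(TIPDS-dioxy)cyclohex-1-ene-1-carboxylate
Conditions: TBSOTf, 2,6-lutidine, CH2Cl2, 0 °C
Reagents that add atoms: tert-butyldimethylsilyl triflate CC(C)(C)[Si](C)(C)OS(=O)(=O)C(F)(F)F
Why: O-silylation with a silyl triflate and a hindered pyridine base covers the flanked secondary hydroxyl without silyl migration or elimination.

Step 14
Reactants: 18 methyl 3α-ArO-4α-(TBSO)-5β,6α-(TIPDS-dioxy)cyclohex-1-ene-1-carboxylate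
Product: 19 3α-ArO-4α-(TBSO)-5β,6α-(TIPDS-dioxy)cyclohex-1-ene-1-carboxylic acid
Conditions: Me3SnOH (8 equiv), ClCH2CH2Cl, 80 °C; brief wash with 5% aq HCl
Reagents that add atoms: trimethyltin hydroxide C[Sn](C)(C)O
Why: Tin-assisted acyl–oxygen hydrolysis of the methyl ester runs under nearly neutral conditions and so avoids hydroxide attack on the disiloxane or the chromone and γ-deprotonation at C3.

Step 15
Reactants: 19 3α-ArO-4α-(TBSO)-5β,6α-(TIPDS-dioxy)cyclohex-1-ene-1-carboxylic acid; 20 4-phenylbutan-2-one (3 equiv)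
Product: 23 1-[3α-ArO-4α-(TBSO)-5β,6α-(TIPDS-dioxy)cyclohex-1-en-1-yl]-5-phenylpentane-1,3-dione, via acid chloride 21 (not isolated), via lithium enolate 22 (not isolated)
Conditions: 19, Me2C=C(Cl)NMe2, CH2Cl2, 0 °C; separately 20, LiN(iPr)2, THF, −78 °C; add 21 to 22, −78 °C; aq NH4Cl
Reagents that add atoms: 1-chloro-N,N,2-trimethylprop-1-en-1-amine CC(C)=C(Cl)N(C)C (Cl, only in 21); lithium diisopropylamide [Li+].CC(C)[N-]C(C)C (Li, only in 22)
Why: Neutral acid chloride formation followed by C-acylation of the kinetic methyl-side lithium enolate (crossed Claisen-type acylation), in which excess enolate deprotonates the product and recycles any enol ester, should give the diketone at low temperature with all stereocentres intact.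

Step 16
Reactants: 23 1-[3α-ArO-4α-(TBSO)-5β,6α-(TIPDS-dioxy)cyclohex-1-en-1-yl]-5-phenylpentane-1,3-dione
Product: 25 8α-ArO-7α-(TBSO)-5α,6β-(TIPDS-dioxy)-2-(2-phenylethyl)-5,6,7,8-tetrahydro-4H-chromen-4-one, via dihydropyranone adduct 24 (not isolated)
Conditions: Pd(OCOCF3)2 (15 mol %), DMSO (30 mol %), CF3CO2H (0.3 equiv), O2 (1 atm), EtOAc, 60 °C
Reagents that add atoms: none
Why: The Z-enol oxygen on C2 adds to C8a, the β-carbon of the C4 enone, in a 6-endo-trig oxa-Michael closure (equally describable as anti oxypalladation of the alkene bound to divalent palladium) from the β face, anti to the pseudoaxial C8 aryloxy group, to give cis-fused 24. Divalent palladium then occupies C4a as its enolate on the α face, syn β-hydride elimination removes the α hydrogen at C8a, and O2 returns zerovalent palladium to the divalent state. The closest known reactions are the palladium-catalysed aerobic cyclisation of 2'-hydroxychalcones to flavones, the Wacker-type closure of β-hydroxy enones to dihydropyranones, and the aerobic dehydrogenation of chromanones and dihydropyranones. No stereocentre is created, since the two transient centres C4a and C8a both end up sp2 and C5 to C8 are not touched. Oxygen rather than C3 attacks because C3 attack would need a four-membered ring, and dehydrogenation toward C5 is shut off because the C5 hydrogen is β, anti to palladium, while only the C4a–C8a alkene completes the conjugated pyranone. Loss of the C5 silyloxy group from the C4a enolate is held back by the disiloxane bridge, which keeps that C–O bond pseudoequatorial near the nodal plane of the enolate, and by the acidic base-free medium, which also keeps the diketone from locking palladium in an O,O-chelate.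

Step 17
Reactants: 25 8α-ArO-7α-(TBSO)-5α,6β-(TIPDS-dioxy)-2-(2-phenylethyl)-5,6,7,8-tetrahydro-4H-chromen-4-one
Product: 26 (5S,6R,7S,8S)-5,6,7-trihydroxy-8-ArO-2-(2-phenylethyl)-5,6,7,8-tetrahydro-4H-chromen-4-one (target)
Conditions: HF·pyridine, pyridine/THF, 0 °C to rt
Reagents that add atoms: none
Why: Fluoride-driven Si–O cleavage in a buffered, weakly acidic medium removes the disiloxane and the silyl ether without base, so the pyranones, the C8 aryl ether and the C5 carbinol are not endangered.

**Stereocentre account**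
- C8 comes from the chiral pool and is retained by the double inversion in step 12.
- C7 comes from the chiral pool and is untouched.
- C6 is erased in step 2 and reset in step 3 under control of the α-face acetonide.
- C5 is set in step 4 by inversion at the epoxide.

**Compound list**

1 | (−)-shikimic acid, (3R,4S,5R)-3,4,5-trihydroxycyclohex-1-ene-1-carboxylic acid | O[C@@H]1C=C(C(=O)O)C[C@@H](O)[C@@H]1O | starting material
2 | methyl shikimate | O[C@@H]1C=C(C(=O)OC)C[C@@H](O)[C@@H]1O | intermediate
3 | methyl 3,4-O-isopropylideneshikimate | CC1(C)O[C@@H]2C=C(C(=O)OC)C[C@@H](O)[C@@H]2O1 | intermediate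
4 | methyl 3,4-O-isopropylidene-5-O-(trifluoromethylsulfonyl)shikimate | CC1(C)O[C@@H]2C=C(C(=O)OC)C[C@@H](OS(=O)(=O)C(F)(F)F)[C@@H]2O1 | intermediate
5 | methyl 3α,4α-(isopropylidenedioxy)cyclohexa-1,5-diene-1-carboxylate | CC1(C)O[C@@H]2C=C(C(=O)OC)C=C[C@@H]2O1 | intermediate
6 | methyl 5β,6β-epoxy-3α,4α-(isopropylidenedioxy)cyclohex-1-ene-1-carboxylate | CC1(C)O[C@@H]2C=C(C(=O)OC)[C@H]3O[C@H]3[C@@H]2O1 | intermediate
7 | methyl 5β,6α-dihydroxy-3α,4α-(isopropylidenedioxy)cyclohex-1-ene-1-carboxylate | CC1(C)O[C@@H]2C=C(C(=O)OC)[C@H](O)[C@@H](O)[C@@H]2O1 | intermediate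
8 | methyl 3α,4α-(isopropylidenedioxy)-5β,6α-(TIPDS-dioxy)cyclohex-1-ene-1-carboxylate | CC1(C)O[C@@H]2C=C(C(=O)OC)[C@H](O[Si]3(C(C)C)C(C)C)[C@@H](O[Si](C(C)C)(C(C)C)O3)[C@@H]2O1 | intermediate
9 | methyl 3α,4α-dihydroxy-5β,6α-(TIPDS-dioxy)cyclohex-1-ene-1-carboxylate | O[C@@H]1C=C(C(=O)OC)[C@H](O[Si]2(C(C)C)C(C)C)[C@@H](O[Si](C(C)C)(C(C)C)O2)[C@@H]1O | intermediate
10 | 3α,4α-cyclic carbonate of 9 | O=C1O[C@@H]2C=C(C(=O)OC)[C@H](O[Si]3(C(C)C)C(C)C)[C@@H](O[Si](C(C)C)(C(C)C)O3)[C@@H]2O1 | intermediate
11 | 2-methoxyhydroquinone | COc1cc(O)ccc1O | starting material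
12 | 1-(2,5-dihydroxy-4-methoxyphenyl)ethanone | CC(=O)c1cc(O)c(OC)cc1O | intermediate
13 | 3-phenylpropanoyl chloride | O=C(Cl)CCc1ccccc1 | starting material
14 | 2-acetyl-5-methoxybenzene-1,4-diyl bis(3-phenylpropanoate) | CC(=O)c1cc(OC(=O)CCc2ccccc2)c(OC)cc1OC(=O)CCc1ccccc1 | intermediate
15 | 4-hydroxy-2-methoxy-5-(3-oxo-5-phenylpentanoyl)phenyl 3-phenylpropanoate | COc1cc(O)c(C(=O)CC(=O)CCc2ccccc2)cc1OC(=O)CCc1ccccc1 | intermediate
16 | 6-hydroxy-7-methoxy-2-(2-phenylethyl)-4H-chromen-4-one | COc1cc2oc(CCc3ccccc3)cc(=O)c2cc1O | intermediate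
17 | methyl 3α-ArO-4α-hydroxy-5β,6α-(TIPDS-dioxy)cyclohex-1-ene-1-carboxylate | COc1cc2oc(CCc3ccccc3)cc(=O)c2cc1O[C@@H]1C=C(C(=O)OC)[C@H](O[Si]2(C(C)C)C(C)C)[C@@H](O[Si](C(C)C)(C(C)C)O2)[C@@H]1O | intermediate
18 | methyl 3α-ArO-4α-(TBSO)-5β,6α-(TIPDS-dioxy)cyclohex-1-ene-1-carboxylate | COc1cc2oc(CCc3ccccc3)cc(=O)c2cc1O[C@@H]1C=C(C(=O)OC)[C@H](O[Si]2(C(C)C)C(C)C)[C@@H](O[Si](C(C)C)(C(C)C)O2)[C@@H]1O[Si](C)(C)C(C)(C)C | intermediate
19 | 3α-ArO-4α-(TBSO)-5β,6α-(TIPDS-dioxy)cyclohex-1-ene-1-carboxylic acid | COc1cc2oc(CCc3ccccc3)cc(=O)c2cc1O[C@@H]1C=C(C(=O)O)[C@H](O[Si]2(C(C)C)C(C)C)[C@@H](O[Si](C(C)C)(C(C)C)O2)[C@@H]1O[Si](C)(C)C(C)(C)C | intermediate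
20 | 4-phenylbutan-2-one | CC(=O)CCc1ccccc1 | starting material
21 | acid chloride of 19 | COc1cc2oc(CCc3ccccc3)cc(=O)c2cc1O[C@@H]1C=C(C(=O)Cl)[C@H](O[Si]2(C(C)C)C(C)C)[C@@H](O[Si](C(C)C)(C(C)C)O2)[C@@H]1O[Si](C)(C)C(C)(C)C | intermediate
22 | lithium 4-phenylbut-1-en-2-olate | [Li+].[O-]C(=C)CCc1ccccc1 | intermediate
23 | 1-[3α-ArO-4α-(TBSO)-5β,6α-(TIPDS-dioxy)cyclohex-1-en-1-yl]-5-phenylpentane-1,3-dione (key-step precursor) | COc1cc2oc(CCc3ccccc3)cc(=O)c2cc1O[C@@H]1C=C(C(=O)CC(=O)CCc2ccccc2)[C@H](O[Si]2(C(C)C)C(C)C)[C@@H](O[Si](C(C)C)(C(C)C)O2)[C@@H]1O[Si](C)(C)C(C)(C)C | intermediate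
24 | cis-fused 4a,5,6,7,8,8a-hexahydrochromen-4-one adduct (O1 on the β face at C8a, H-4a and H-8a α) | COc1cc2oc(CCc3ccccc3)cc(=O)c2cc1O[C@@H]1[C@H]2OC(CCc3ccccc3)=CC(=O)[C@H]2[C@H](O[Si]2(C(C)C)C(C)C)[C@@H](O[Si](C(C)C)(C(C)C)O2)[C@@H]1O[Si](C)(C)C(C)(C)C | intermediate
25 | 8α-ArO-7α-(TBSO)-5α,6β-(TIPDS-dioxy)-2-(2-phenylethyl)-5,6,7,8-tetrahydro-4H-chromen-4-one (key-step product) | COc1cc2oc(CCc3ccccc3)cc(=O)c2cc1O[C@@H]1c2oc(CCc3ccccc3)cc(=O)c2[C@H](O[Si]2(C(C)C)C(C)C)[C@@H](O[Si](C(C)C)(C(C)C)O2)[C@@H]1O[Si](C)(C)C(C)(C)C | intermediate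
26 | (5S,6R,7S,8S)-5,6,7-trihydroxy-8-ArO-2-(2-phenylethyl)-5,6,7,8-tetrahydro-4H-chromen-4-one, CNP0125425.2 | COc1cc2oc(CCc3ccccc3)cc(=O)c2cc1O[C@@H]1c2oc(CCc3ccccc3)cc(=O)c2[C@H](O)[C@@H](O)[C@@H]1O | target

Total step count: 17.
Longest linear sequence: 13 (steps 1–7 and 12–17).

**Steps most likely to fail**

1. Step 16.
   - What may go wrong: trapping of the catalyst as an inert O,O-diketonate chelate, slow closure onto the hindered C8a, ionisation of the allylic aryl ether by transient zerovalent palladium, or β-elimination at C5 followed by aromatisation.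
   - Fallback (stepwise, no catalytic turnover needed): starting from 23, the oxa-Michael closure is run alone with CF3CO2H in CH2Cl2 and the dihydropyranone 24 is isolated. Soft enolisation with Me3SiOTf and Et3N gives the 4-trimethylsilyloxy-8aH-pyran silyl dienol ether F1. Hydride abstraction from C8a with DDQ in CH2Cl2 (silyl enol ether dehydrogenation, related to the Saegusa–Ito oxidation) passes through the 4-silyloxypyrylium ion and returns to the route at 25.

2. Step 12.
   - What may go wrong: β-hydride elimination of the allylpalladium intermediate toward C4 with later aromatisation, sluggish ionisation of the hindered electron-poor alkene, or erosion of stereospecificity by palladium-for-palladium displacement.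
   - Fallback (one SN2 inversion instead of two): starting from 9, activated MnO2 oxidises only the allylic hydroxyl to the 4α-hydroxy-3-enone F2. TBSOTf with 2,6-lutidine gives the 4-O-TBS enone F3. Luche reduction (NaBH4, CeCl3·7H2O, MeOH, −78 °C) should deliver hydride axially from the α face of the locked ring to give the equatorial 3β-alcohol F4. Mitsunobu etherification with 16 (PPh3, DIAD, toluene) inverts C3 and returns to the route at 18.

3. Step 15.
   - What may go wrong: O-acylation of the enolate, γ-deprotonation at C3 with elimination and aromatisation, or proton transfer from the CH2 next to C2 of the aromatic chromone.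
   - Fallback (an alkyne nucleophile in place of an enolate, amine bases only): starting from 19 through 21, coupling with 4-phenylbut-1-yne under copper iodide CuI (cat.) and Et3N in THF gives the alkenyl ynone F5. Conjugate addition of Et2NH gives the (E)-β-diethylamino enone F6. Mild hydrolysis with aqueous oxalic acid in THF returns to the route at 23.

**Further compounds**

F1 | step 16 | 4-trimethylsilyloxy-8aH-pyran silyl dienol ether of 24 | COc1cc2oc(CCc3ccccc3)cc(=O)c2cc1O[C@@H]1[C@H]2OC(CCc3ccccc3)=CC(O[Si](C)(C)C)=C2[C@H](O[Si]2(C(C)C)C(C)C)[C@@H](O[Si](C(C)C)(C(C)C)O2)[C@@H]1O[Si](C)(C)C(C)(C)C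
F2 | step 12 | methyl 4α-hydroxy-3-oxo-5β,6α-(TIPDS-dioxy)cyclohex-1-ene-1-carboxylate | O=C1C=C(C(=O)OC)[C@H](O[Si]2(C(C)C)C(C)C)[C@@H](O[Si](C(C)C)(C(C)C)O2)[C@@H]1O
F3 | step 12 | methyl 3-oxo-4α-(TBSO)-5β,6α-(TIPDS-dioxy)cyclohex-1-ene-1-carboxylate | O=C1C=C(C(=O)OC)[C@H](O[Si]2(C(C)C)C(C)C)[C@@H](O[Si](C(C)C)(C(C)C)O2)[C@@H]1O[Si](C)(C)C(C)(C)C
F4 | step 12 | methyl 3β-hydroxy-4α-(TBSO)-5β,6α-(TIPDS-dioxy)cyclohex-1-ene-1-carboxylate | O[C@H]1C=C(C(=O)OC)[C@H](O[Si]2(C(C)C)C(C)C)[C@@H](O[Si](C(C)C)(C(C)C)O2)[C@@H]1O[Si](C)(C)C(C)(C)C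
F5 | step 15 | 1-[3α-ArO-4α-(TBSO)-5β,6α-(TIPDS-dioxy)cyclohex-1-en-1-yl]-5-phenylpent-2-yn-1-one | COc1cc2oc(CCc3ccccc3)cc(=O)c2cc1O[C@@H]1C=C(C(=O)C#CCCc2ccccc2)[C@H](O[Si]2(C(C)C)C(C)C)[C@@H](O[Si](C(C)C)(C(C)C)O2)[C@@H]1O[Si](C)(C)C(C)(C)C
F6 | step 15 | (E)-3-(diethylamino)-1-[3α-ArO-4α-(TBSO)-5β,6α-(TIPDS-dioxy)cyclohex-1-en-1-yl]-5-phenylpent-2-en-1-one | COc1cc2oc(CCc3ccccc3)cc(=O)c2cc1O[C@@H]1C=C(C(=O)/C=C(/N(CC)CC)CCc2ccccc2)[C@H](O[Si]2(C(C)C)C(C)C)[C@@H](O[Si](C(C)C)(C(C)C)O2)[C@@H]1O[Si](C)(C)C(C)(C)C
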